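**A direct plan and its weak points**

A direct plan would O-allylate 2-bromo-6-methoxyphenol A1 to the allyl ether A2 and join A2 to eugenol A3 by a copper-catalysed Ullmann etherification, giving the diaryl ether A4. It would then move the allyl group from oxygen to the para carbon by a thermal Claisen/Cope sequence to the phenol A5 (dehydrodieugenol B), and finally couple the oxygen of A5 oxidatively to the free ortho carbon of a second molecule of A3.
- The final aerobic cross-dehydrogenative C–O coupling of the phenols A5 and A3 would be the weakest step. Phenoxyl radicals of A3 also pair with themselves through carbon or oxygen, the product is again an oxidisable phenol that can grow to oligomers, and three allyl groups would face radicals in the last step.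
- The para-Claisen rearrangement of A4 near 195 °C would have to pass through two blocked ortho-dienones, one of which can expel aryloxide. The whole detour of O-allylation of A1 and migration would place a single allyl group.
- The Ullmann etherification would use the electron-rich aryl bromide A2, made from A1 and flanked by an allyloxy group. It is hindered, and hot copper and base may cleave or isomerise the allyl ether.

**Retrosynthetic overview of the new route**

- In every ring the allyl carbon is para to a ring oxygen: C4 of ring A to the A–O–B oxygen, C4 of ring B to the B–O–C oxygen (on C1 of ring B), C4 of ring C to the OH. Written as formyl groups, these three carbons make both diaryl ether bonds fluoride SNAr disconnections.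
- The ether bonds are cut on the other side of each oxygen: O(on C2 of ring B)–C1(ring A) and O(on C2 of ring C)–C1(ring B). Three benzaldehydes are joined around ring B in one flask, with ring B acting first as nucleophile and then as electrophile.
- All three allyl groups are then made together from the three formyl groups, by vinyl addition and palladium-catalysed formate hydrogenolysis with allylic transposition.
- No oxidative or copper-mediated C–O coupling and no Claisen rearrangement is used. No allyl group exists before the last step, and the ring C formyl group also directs which catechol oxygen is arylated.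

Key step: step 3

Remark: the target is achiral. The only stereocentres on the way (three carbinol carbons in 9 and 10) form without control and are removed in step 5. Compounds 1 and 6 are taken as commercial.

**Route**

Step 1
Reactants: 1 4-fluoro-3-methoxybenzaldehyde
Product: 2 2-(4-fluoro-3-methoxyphenyl)-1,3-dioxolane
Conditions: ethylene glycol (1.5 equiv), TsOH·H2O (2 mol%), toluene, reflux, Dean–Stark
Reagents that add atoms: ethylene glycol, OCCO
Why: Acid-catalysed acetalisation with azeotropic removal of water masks the aldehyde, which the pinacolborane formed in step 2 would otherwise reduce; no stereocentre is formed.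

Step 2
Reactants: 2 2-(4-fluoro-3-methoxyphenyl)-1,3-dioxolane
Product: 5 4-fluoro-3-hydroxy-5-methoxybenzaldehyde, via pinacol arylboronate 3 (not isolated), via phenol acetal 4 (not isolated)
Conditions: [Ir(OMe)(cod)]2 (1.5 mol%), 4,4'-di-tert-butyl-2,2'-bipyridine (3 mol%), B2pin2 (1.0 equiv), THF, 80 °C; then 30% H2O2, 2 M NaOH, 0 °C to rt; then Na2SO3 (quench), 2 M HCl, THF, rt
Reagents that add atoms: bis(pinacolato)diboron, CC1(C)OB(OC1(C)C)B1OC(C)(C)C(C)(C)O1 (boron, held only in 3); hydrogen peroxide, OO (phenol oxygen); water, O (aldehyde oxygen)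
Why: Sterically controlled iridium-catalysed C–H borylation should take the only ring hydrogen not ortho to a large group (C5, next to the small fluorine, whereas H2 lies between acetal and methoxy and H6 beside the acetal), alkaline peroxide then oxidises the arylboronate to the phenol at the same carbon, and dilute acid unmasks the aldehyde; no stereocentre is formed.

Step 3
Reactants: 5 4-fluoro-3-hydroxy-5-methoxybenzaldehyde; 1 4-fluoro-3-methoxybenzaldehyde; 6 3,4-dihydroxy-5-methoxybenzaldehyde (5-hydroxyvanillin)
Product: 8 3-[4-formyl-2-(4-formyl-2-methoxyphenoxy)-6-methoxyphenoxy]-4-hydroxy-5-methoxybenzaldehyde, via fluoro dialdehyde 7 (not isolated)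
Conditions: 5 (1.0 equiv), 1 (1.1 equiv), K2CO3 (1.5 equiv), DMSO, 100 °C, Ar; then 6 (1.3 equiv), K2CO3 (3 equiv), 125 °C; 1 M HCl work-up
Reagents that add atoms: none
Why: Two addition–elimination SNAr reactions run in sequence through Meisenheimer complexes stabilised by a para-formyl group: the phenoxide of 5 displaces fluoride from 1 (ring B oxygen to C1 of ring A), then the 3-oxide of doubly deprotonated 6 displaces the fluoride of 7 (ring C oxygen to C1 of ring B, the carbon para to the ring B formyl group). The substrate gates the sequence: as a phenoxide, 5 carries an ortho oxide that switches off its own C–F bond, so it acts only as a nucleophile, and its O-arylation switches that C–F bond on for the second stage. The closest known reaction types are the diaryl ether synthesis from 4-fluorobenzaldehydes and phenols with K2CO3 in dipolar aprotic solvents and the 3-O-selective functionalisation of 3,4-dihydroxybenzaldehydes through their dianions; no ring is closed and no stereocentre is formed. Stage 1 needs 1 to react before 7, which the greater hindrance of the doubly ortho-oxygenated fluoride of 7 and the slight excess of 1 should secure. Stage 2 needs the 3-oxygen of 6 to react rather than the 4-oxygen: the 4-oxide is a vinylogous carboxylate flanked on both sides while the 3-oxide is localised and more nucleophilic, and any 4-O-aryl isomer can correct itself by Smiles rearrangement through a spiro Meisenheimer complex on the activated ring B toward the more stable para-formyl phenoxide. Fluoride is a far better SNAr leaving group than aryloxide, which should keep the first ether bond intact, and the hindered, delocalised phenoxide of 8 should not react further.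

Step 4
Reactants: 8 3-[4-formyl-2-(4-formyl-2-methoxyphenoxy)-6-methoxyphenoxy]-4-hydroxy-5-methoxybenzaldehyde
Product: 10 tetrakis(methyl carbonate) of triol 9 (three 1-arylallyl methyl carbonates and one aryl methyl carbonate; mixture of diastereomers), via triol bromomagnesium salt 9 (not isolated)
Conditions: CH2=CHMgBr (5 equiv), THF, −20 °C to rt; then ClCO2Me (7 equiv), 0 °C to rt
Reagents that add atoms: vinylmagnesium bromide, C=C[Mg]Br; methyl chloroformate, COC(=O)Cl
Why: Grignard 1,2-addition to the three aldehydes (one equivalent is spent on the phenol, and the phenoxide-bearing ring C aldehyde should react with the excess as vanillin does) is followed by trapping of all four magnesium oxides as methyl carbonates in the same flask, which also guards the ring C phenol against quinone methide formation; the three carbinol stereocentres form without control and are removed in step 5.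

Step 5
Reactants: 10 tetrakis(methyl carbonate) of triol 9
Product: 12 4-allyl-2-[4-allyl-2-(4-allyl-2-methoxyphenoxy)-6-methoxyphenoxy]-6-methoxyphenol (target), via triallyl aryl methyl carbonate 11 (not isolated)
Conditions: Pd2(dba)3 (2.5 mol%), PBu3 (10 mol%), HCO2H (6 equiv), Et3N (8 equiv), THF, rt; then K2CO3 (0.5 equiv), MeOH, rt
Reagents that add atoms: none
Why: Tsuji–Trost ionisation of each allylic carbonate by zerovalent palladium gives a 1-arylallyl palladium formate that loses CO2 and delivers hydride to the substituted benzylic terminus from the σ-allyl form with palladium on the unsubstituted carbon, the course known for formate hydrogenolysis with monodentate trialkylphosphines, so each carbonate should give an allyl group (branched and rearranged linear carbonates converge on the same π-allyl complex, which has no β-hydrogen for diene formation), and mild methanolysis then frees the phenol; the three stereocentres of 10 vanish.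

**Compound list**

1 | 4-fluoro-3-methoxybenzaldehyde | COc1cc(C=O)ccc1F | starting material
2 | 2-(4-fluoro-3-methoxyphenyl)-1,3-dioxolane | COc1cc(C2OCCO2)ccc1F | intermediate
3 | 2-[5-(1,3-dioxolan-2-yl)-2-fluoro-3-methoxyphenyl]-4,4,5,5-tetramethyl-1,3,2-dioxaborolane (not isolated) | COc1cc(C2OCCO2)cc(B2OC(C)(C)C(C)(C)O2)c1F | intermediate
4 | 5-(1,3-dioxolan-2-yl)-2-fluoro-3-methoxyphenol (not isolated) | COc1cc(C2OCCO2)cc(O)c1F | intermediate
5 | 4-fluoro-3-hydroxy-5-methoxybenzaldehyde | COc1cc(C=O)cc(O)c1F | intermediate
6 | 3,4-dihydroxy-5-methoxybenzaldehyde (5-hydroxyvanillin) | COc1cc(C=O)cc(O)c1O | starting material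
7 | 4-fluoro-3-(4-formyl-2-methoxyphenoxy)-5-methoxybenzaldehyde (not isolated) | COc1cc(C=O)ccc1Oc1cc(C=O)cc(OC)c1F | intermediate
8 | 3-[4-formyl-2-(4-formyl-2-methoxyphenoxy)-6-methoxyphenoxy]-4-hydroxy-5-methoxybenzaldehyde | COc1cc(C=O)ccc1Oc1cc(C=O)cc(OC)c1Oc1cc(C=O)cc(OC)c1O | intermediate
9 | 4-(1-hydroxyprop-2-en-1-yl)-2-{4-(1-hydroxyprop-2-en-1-yl)-2-[4-(1-hydroxyprop-2-en-1-yl)-2-methoxyphenoxy]-6-methoxyphenoxy}-6-methoxyphenol (mixture of diastereomers; present as its tetrakis(bromomagnesium) salt, not isolated) | C=CC(O)c1ccc(Oc2cc(C(O)C=C)cc(OC)c2Oc2cc(C(O)C=C)cc(OC)c2O)c(OC)c1 | intermediate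
10 | 2-methoxy-4-[1-(methoxycarbonyloxy)prop-2-en-1-yl]-6-{2-methoxy-4-[1-(methoxycarbonyloxy)prop-2-en-1-yl]-6-{2-methoxy-4-[1-(methoxycarbonyloxy)prop-2-en-1-yl]phenoxy}phenoxy}phenyl methyl carbonate (mixture of diastereomers) | C=CC(OC(=O)OC)c1ccc(Oc2cc(C(OC(=O)OC)C=C)cc(OC)c2Oc2cc(C(OC(=O)OC)C=C)cc(OC)c2OC(=O)OC)c(OC)c1 | intermediate
11 | 4-allyl-2-[4-allyl-2-(4-allyl-2-methoxyphenoxy)-6-methoxyphenoxy]-6-methoxyphenyl methyl carbonate (not isolated) | C=CCc1ccc(Oc2cc(CC=C)cc(OC)c2Oc2cc(CC=C)cc(OC)c2OC(=O)OC)c(OC)c1 | intermediate
12 | 4-allyl-2-[4-allyl-2-(4-allyl-2-methoxyphenoxy)-6-methoxyphenoxy]-6-methoxyphenol (achiral) | C=CCc1ccc(Oc2cc(CC=C)cc(OC)c2Oc2cc(CC=C)cc(OC)c2O)c(OC)c1 | target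

**Step count and risks**

Total steps: 5. Longest linear sequence: 5 (1 → 2 → 5 → 8 → 10 → 12).

Steps most likely to fail:

1. Step 3. The phenoxide of 5 may add to the growing fluoride 7 instead of 1 and give oligomers, substitution at the doubly flanked fluoride of 7 may be slow, or the catechol may be arylated on the wrong oxygen without later correction. The fallback joins rings B and C first, with both questions removed by benzyl ethers; it sets out from 5 and 6 and returns at 8. Compound 5 would be benzylated (BnBr, K2CO3, DMF) to 3-(benzyloxy)-4-fluoro-5-methoxybenzaldehyde F1, and 6 would be benzylated only at its acidic 4-OH (BnBr, NaHCO3, DMF, 40 °C) to 4-(benzyloxy)-3-hydroxy-5-methoxybenzaldehyde F2. SNAr of F2 on F1 (K2CO3, DMSO, 120 °C) should give 4-(benzyloxy)-3-[2-(benzyloxy)-4-formyl-6-methoxyphenoxy]-5-methoxybenzaldehyde F3. BCl3 with pentamethylbenzene (CH2Cl2, −78 °C) would remove both benzyl groups to give 3-(4-formyl-2-hydroxy-6-methoxyphenoxy)-4-hydroxy-5-methoxybenzaldehyde F4. The ordinary ring B phenoxide of F4 would then be arylated with 1 (K2CO3, DMSO, 100 °C) in preference to the hindered para-formyl phenoxide of ring C, giving 8.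

2. Step 5. Hydride may be delivered to the terminal carbon of the π-allyl complex, or palladium hydride may move the new double bonds into conjugation; either would give propenyl isomers that are hard to separate. The fallback uses a silicon-controlled allylic transposition instead; it sets out from 8 and returns at 12. Wittig reaction of 8 with the ylide from (2-trimethylsilylethyl)triphenylphosphonium iodide and n-BuLi (excess, THF, −78 °C to rt) should give 2-methoxy-6-{2-methoxy-6-[2-methoxy-4-(3-trimethylsilylprop-1-enyl)phenoxy]-4-(3-trimethylsilylprop-1-enyl)phenoxy}-4-(3-trimethylsilylprop-1-enyl)phenol F5 as an E/Z mixture. Protodesilylation of F5 (CF3CO2H, CH2Cl2, 0 °C) places the proton on the benzylic carbon γ to silicon (SE2′) for both alkene geometries and should give 12.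

3. Step 4. Addition to the phenoxide-deactivated ring C aldehyde may stay incomplete, or the 1-arylallyl carbonates may ionise and decompose on handling. The fallback builds the allyl groups from benzylic electrophiles and a vinyl nucleophile, with no allylic carbonate; it sets out from 8 and returns at 12. Compound 8 would be pivaloylated (PivCl, Et3N, DMAP, CH2Cl2) to 2-[4-formyl-2-(4-formyl-2-methoxyphenoxy)-6-methoxyphenoxy]-4-formyl-6-methoxyphenyl pivalate F6. Reduction (NaBH4, THF/MeOH, 0 °C) would give 4-(hydroxymethyl)-2-{4-(hydroxymethyl)-2-[4-(hydroxymethyl)-2-methoxyphenoxy]-6-methoxyphenoxy}-6-methoxyphenyl pivalate F7, and SOCl2 with pyridine (CH2Cl2, 0 °C) would give 4-(chloromethyl)-2-{4-(chloromethyl)-2-[4-(chloromethyl)-2-methoxyphenoxy]-6-methoxyphenoxy}-6-methoxyphenyl pivalate F8. Threefold Stille coupling (tributyl(vinyl)stannane, Pd(PPh3)4, toluene, 90 °C) would give 4-allyl-2-[4-allyl-2-(4-allyl-2-methoxyphenoxy)-6-methoxyphenoxy]-6-methoxyphenyl pivalate F9, and NaOMe in MeOH at rt would cleave the pivalate to 12.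

**Further compounds**

F1 | step 3 | 3-(benzyloxy)-4-fluoro-5-methoxybenzaldehyde | COc1cc(C=O)cc(OCc2ccccc2)c1F
F2 | step 3 | 4-(benzyloxy)-3-hydroxy-5-methoxybenzaldehyde | COc1cc(C=O)cc(O)c1OCc1ccccc1
F3 | step 3 | 4-(benzyloxy)-3-[2-(benzyloxy)-4-formyl-6-methoxyphenoxy]-5-methoxybenzaldehyde | COc1cc(C=O)cc(OCc2ccccc2)c1Oc1cc(C=O)cc(OC)c1OCc1ccccc1
F4 | step 3 | 3-(4-formyl-2-hydroxy-6-methoxyphenoxy)-4-hydroxy-5-methoxybenzaldehyde | COc1cc(C=O)cc(O)c1Oc1cc(C=O)cc(OC)c1O
F5 | step 5 | 2-methoxy-6-{2-methoxy-6-[2-methoxy-4-(3-trimethylsilylprop-1-enyl)phenoxy]-4-(3-trimethylsilylprop-1-enyl)phenoxy}-4-(3-trimethylsilylprop-1-enyl)phenol (E/Z mixture) | C[Si](C)(C)CC=Cc1ccc(Oc2cc(C=CC[Si](C)(C)C)cc(OC)c2Oc2cc(C=CC[Si](C)(C)C)cc(OC)c2O)c(OC)c1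
F6 | step 4 | 2-[4-formyl-2-(4-formyl-2-methoxyphenoxy)-6-methoxyphenoxy]-4-formyl-6-methoxyphenyl pivalate | COc1cc(C=O)ccc1Oc1cc(C=O)cc(OC)c1Oc1cc(C=O)cc(OC)c1OC(=O)C(C)(C)C
F7 | step 4 | 4-(hydroxymethyl)-2-{4-(hydroxymethyl)-2-[4-(hydroxymethyl)-2-methoxyphenoxy]-6-methoxyphenoxy}-6-methoxyphenyl pivalate | COc1cc(CO)ccc1Oc1cc(CO)cc(OC)c1Oc1cc(CO)cc(OC)c1OC(=O)C(C)(C)C
F8 | step 4 | 4-(chloromethyl)-2-{4-(chloromethyl)-2-[4-(chloromethyl)-2-methoxyphenoxy]-6-methoxyphenoxy}-6-methoxyphenyl pivalate | COc1cc(CCl)ccc1Oc1cc(CCl)cc(OC)c1Oc1cc(CCl)cc(OC)c1OC(=O)C(C)(C)C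
F9 | step 4 | 4-allyl-2-[4-allyl-2-(4-allyl-2-methoxyphenoxy)-6-methoxyphenoxy]-6-methoxyphenyl pivalate | C=CCc1ccc(Oc2cc(CC=C)cc(OC)c2Oc2cc(CC=C)cc(OC)c2OC(=O)C(C)(C)C)c(OC)c1
A1 | direct plan | 2-bromo-6-methoxyphenol | COc1cccc(Br)c1O
A2 | direct plan | 2-(allyloxy)-1-bromo-3-methoxybenzene | C=CCOc1c(Br)cccc1OC
A3 | direct plan | eugenol (4-allyl-2-methoxyphenol) | C=CCc1ccc(O)c(OC)c1
A4 | direct plan | 2-(allyloxy)-1-(4-allyl-2-methoxyphenoxy)-3-methoxybenzene | C=CCOc1c(OC)cccc1Oc1ccc(CC=C)cc1OC
A5 | direct plan | dehydrodieugenol B (4-allyl-2-(4-allyl-2-methoxyphenoxy)-6-methoxyphenol) | C=CCc1cc(OC)c(O)c(Oc2ccc(CC=C)cc2OC)c1
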